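**Plan**
1. Retrosynthesis (flavanone numbering; ring A = phloroglucinol ring, ring C = pyranone, ring B = aryl on C2, ring D = dimethylpyran): the two methoxymethyl (MOM) ethers on O5 and O7 are cut first, then ring C is cut twice in one operation, at C4–C4a (aryl–carbonyl) and at O1–C8a (aryl–oxygen).
2. This leaves a ring A aryne (C4a≡C8a, prenyl on C8, protected oxygens on C5 and C7) and an (S)-β-hydroxy dimethylamide carrying rings B and D. The aryne goes back to phloroglucinol, the amide to methyl 4-hydroxybenzoate, isoprene and N,N-dimethylacetamide.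
3. Enabling feature: C8a (bearing O1) and C4a (bearing the C4 carbonyl) are adjacent ring A carbons, C4a lies between O1 and O5, and C8 is blocked by prenyl. An aryne across C4a–C8a is polarised by the C5 oxygen, so the alkoxide enters at C8a and the carbanion arises at C4a, five atoms from the amide carbonyl.
4. Forward: ring D is fused to ring B, the three-carbon chain is added by Claisen condensation and the carbinol is set. Ring A is dressed in parallel (MOM ethers, prenyl by Claisen rearrangement, silyl triflate). Ring C closes in the aryne alkoxylation–acylation domino, and deprotection ends the route.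
5. Stereochemistry: the only stereocentre, C2, is set by asymmetric transfer hydrogenation of the β-keto amide. No bond at C2 is made or broken afterwards, because O1 is arylated (C2 is not alkylated) and the ketone stays masked until the acidic quench.

Key step: step 10

Assumption: the tert-butyl carbonate of 2-methylbut-3-en-2-ol used in step 5 is treated as a purchasable reagent; it is otherwise one acylation away from the alcohol and the chemistry is unchanged.

**Step 1**
Reactants: 1 methyl 4-hydroxybenzoate; 2 isoprene
Product: 4 methyl 2,2-dimethylchroman-6-carboxylate, via prenylphenol 3 (not isolated)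
Conditions: 2 (1.5 equiv), 85% H3PO4, xylene, 35 °C
Reagents that add atoms: none
Why: acid-catalysed Friedel–Crafts prenylation ortho to the hydroxyl (para is blocked by the ester) followed by Markovnikov hydroalkoxylation of the trisubstituted alkene (phenol–isoprene chroman annulation) should build ring D; no stereocentre arises.

**Step 2**
Reactants: 4 methyl 2,2-dimethylchroman-6-carboxylate; 5 N,N-dimethylacetamide
Product: 7 3-(2,2-dimethylchroman-6-yl)-N,N-dimethyl-3-oxopropanamide, via lithium enolate 6 (not isolated)
Conditions: 5 (2.2 equiv), LiN(i-Pr)2 (2.2 equiv, commercial solution), THF, −78 °C; then 4, −78 → 0 °C; aq. NH4Cl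
Reagents that add atoms: none
Why: crossed Claisen condensation of an amide enolate with a non-enolisable aryl ester; the second equivalent of enolate deprotonates the β-keto amide and so stops further addition.

**Step 3**
Reactants: 7 3-(2,2-dimethylchroman-6-yl)-N,N-dimethyl-3-oxopropanamide
Product: 8 (3S)-3-(2,2-dimethylchroman-6-yl)-3-hydroxy-N,N-dimethylpropanamide
Conditions: RuCl(p-cymene)[(S,S)-TsDPEN] (1 mol %), HCO2H/Et3N (5:2), DMF, 40 °C
Reagents that add atoms: none
Why: Noyori–Ikariya asymmetric transfer hydrogenation of an aryl ketone; the CH/π contact between the η6-cymene and the aryl group directs hydride to the same face as in acetophenone, which for ArCOCH2X with the (S,S) ligand should give the (S) carbinol.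

**Step 4**
Reactants: 9 phloroglucinol
Product: 11 3,5-bis(methoxymethoxy)phenol, via mono ether 10 (not isolated)
Conditions: MOMCl (2.1 equiv), i-Pr2NEt (2.5 equiv), DMF, 0 °C → rt; chromatographic removal of mono- and tris-ethers
Reagents that add atoms: chloromethyl methyl ether (MOMCl), COCCl
Why: O-alkylation of a phenol with an α-chloro ether (MOM protection); the three hydroxyls are equivalent, so the bis-ether is a single constitutional isomer and is separated from the statistical by-products.

**Step 5**
Reactants: 11 3,5-bis(methoxymethoxy)phenol; 12 tert-butyl (2-methylbut-3-en-2-yl) carbonate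
Product: 13 1,3-bis(methoxymethoxy)-5-[(2-methylbut-3-en-2-yl)oxy]benzene
Conditions: 12 (1.5 equiv), Pd(PPh3)4 (2 mol %), THF, 0 °C → rt
Reagents that add atoms: none
Why: Tsuji–Trost O-allylation; decarboxylation gives tert-butoxide and a 1,1-dimethyl-π-allyl palladium cation, which the phenoxide attacks at the more substituted terminus under kinetic control to give the tertiary ether.

**Step 6**
Reactants: 13 1,3-bis(methoxymethoxy)-5-[(2-methylbut-3-en-2-yl)oxy]benzene
Product: 15 3,5-bis(methoxymethoxy)-2-(3-methylbut-2-en-1-yl)phenol, via dienone 14 (not isolated)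
Conditions: N,N-diethylaniline/xylene (1:4), 130 °C
Reagents that add atoms: none
Why: aromatic Claisen rearrangement ([3,3] shift) to one of the two equivalent ortho carbons, followed by enolisation, places the linear prenyl group next to the free hydroxyl, i.e. at the future C8.

**Step 7**
Reactants: 15 3,5-bis(methoxymethoxy)-2-(3-methylbut-2-en-1-yl)phenol
Product: 16 3,5-bis(methoxymethoxy)-2-(3-methylbut-2-en-1-yl)phenyl isopropylcarbamate
Conditions: i-PrNCO (1.5 equiv), Et3N (0.2 equiv), CH2Cl2, rt
Reagents that add atoms: isopropyl isocyanate, CC(C)N=C=O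
Why: base-catalysed addition of the phenol to an isocyanate (carbamoylation) installs a strong, later base-cleavable ortho-directing group on the oxygen that will become the leaving group.

**Step 8**
Reactants: 16 3,5-bis(methoxymethoxy)-2-(3-methylbut-2-en-1-yl)phenyl isopropylcarbamate
Product: 20 3,5-bis(methoxymethoxy)-2-(3-methylbut-2-en-1-yl)-6-(trimethylsilyl)phenyl isopropylcarbamate, via N-silyl carbamate 17 (not isolated), via aryllithium 18 (not isolated), via bis-silyl carbamate 19 (not isolated)
Conditions: TBSOTf (1.1 equiv), TMEDA (1.1 equiv), Et2O, 0 °C → rt; TMEDA (2.2 equiv), n-BuLi (2.2 equiv), −78 °C; TMSCl (3.5 equiv), −78 °C → rt; cold dilute aq. NaHSO4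
Reagents that add atoms: chlorotrimethylsilane (TMSCl), C[Si](C)(C)Cl
Why: directed ortho-metalation; after in-situ N-silylation the carbamate and the neighbouring MOM ether cooperate at the only ring C–H ortho to the carbamate (the future C4a), the aryllithium is silylated, and the N–Si bond is hydrolysed on work-up.

**Step 9**
Reactants: 20 3,5-bis(methoxymethoxy)-2-(3-methylbut-2-en-1-yl)-6-(trimethylsilyl)phenyl isopropylcarbamate
Product: 22 3,5-bis(methoxymethoxy)-2-(3-methylbut-2-en-1-yl)-6-(trimethylsilyl)phenyl trifluoromethanesulfonate, via silyl phenol 21 (not isolated)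
Conditions: DBU (1.5 equiv), Et2NH (1.2 equiv), MeCN, 40 °C; then PhNTf2 (1.5 equiv), rt
Reagents that add atoms: N-phenylbis(trifluoromethanesulfonimide) (PhNTf2), O=S(=O)(N(c1ccccc1)S(=O)(=O)C(F)(F)F)C(F)(F)F
Why: E1cB cleavage of the N-monosubstituted carbamate (the isocyanate is scavenged by Et2NH) frees the phenoxide, which is triflated in the same flask to give the o-silylaryl triflate aryne precursor.

**Step 10**
Reactants: 8 (3S)-3-(2,2-dimethylchroman-6-yl)-3-hydroxy-N,N-dimethylpropanamide; 22 3,5-bis(methoxymethoxy)-2-(3-methylbut-2-en-1-yl)-6-(trimethylsilyl)phenyl trifluoromethanesulfonate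
Product: 27 (2S)-2-(2,2-dimethylchroman-6-yl)-5,7-bis(methoxymethoxy)-8-(3-methylbut-2-en-1-yl)chroman-4-one, via potassium alkoxide 23 (not isolated), via aryne 24 (not isolated), via aryl anion 25 (not isolated), via hemiaminal alkoxide 26 (not isolated)
Conditions: 8 (1.3 equiv), KH (1.3 equiv), THF, 0 °C; then KF (3 equiv), 18-crown-6 (3 equiv), slow addition of 22 (1.0 equiv), THF, −20 → 0 °C; AcOH (excess), −20 °C, then aq. phosphate buffer pH 5
Reagents that add atoms: none
Why: Proposed new method: fluoride removes the silyl group of 22 and expels triflate to give aryne 24 (C4a≡C8a of ring A); the preformed potassium alkoxide 23 adds to C8a, the aryne carbon remote from the inductively withdrawing C5 oxygen, so that the carbanion arises at C4a between O1 and O5 (25) and attacks the amide carbonyl five atoms away, forming C4–C4a and closing ring C in a 6-exo-trig mode to the hemiaminal alkoxide 26. The closest known reaction type is the fluoride-mediated annulation of arynes with salicylate esters to xanthones (aryloxide addition, then anionic acyl substitution), supported by aryne insertion into amide bonds and by Parham cycliacylation; new here are an aliphatic alkoxide carrying a β-amide and a pentasubstituted aryne. No stereocentre is created: C2 comes from step 3 and keeps its (S) configuration because the aryl–oxygen bond, not the benzylic C–O bond, is formed, which avoids the ionisation that a p-alkoxybenzylic leaving group would suffer. The selectivities needed are alkoxide attack at C8a and not at C4a, secured by the aryne distortion caused by the C5 methoxymethoxy group, which should outweigh the steric bias of the C8 prenyl group, and acylation of 25 in preference to protonation, secured by the absence of any O–H donor once the alcohol has been deprotonated by KH. Base-induced ring opening to the chalcone and loss of configuration should not occur, because a dimethylamide ion is too poor a leaving group for 26 to collapse, so the ketone is released only in the acetic acid quench.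

**Step 11**
Reactants: 27 (2S)-2-(2,2-dimethylchroman-6-yl)-5,7-bis(methoxymethoxy)-8-(3-methylbut-2-en-1-yl)chroman-4-one
Product: 29 euchrenone a16 [(2S)-2-(2,2-dimethylchroman-6-yl)-5,7-dihydroxy-8-(3-methylbut-2-en-1-yl)chroman-4-one], via 7-MOM ether 28 (not isolated)
Conditions: 3 M aq. HCl/MeOH (1:5), 45 °C
Reagents that add atoms: none
Why: acid-catalysed acetal exchange with methanol (MOM cleavage), the C5 acetal next to the carbonyl leaving first; C2 is untouched because no base is present, and brief mild acid should spare the prenyl group and ring D.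

**Compound list**
1 | methyl 4-hydroxybenzoate | COC(=O)c1ccc(O)cc1 | starting material
2 | isoprene (2-methylbuta-1,3-diene) | C=CC(C)=C | starting material
3 | methyl 4-hydroxy-3-(3-methylbut-2-en-1-yl)benzoate (not isolated) | COC(=O)c1ccc(O)c(CC=C(C)C)c1 | intermediate
4 | methyl 2,2-dimethylchroman-6-carboxylate | COC(=O)c1ccc2OC(C)(C)CCc2c1 | intermediate
5 | N,N-dimethylacetamide | CC(=O)N(C)C | starting material
6 | lithium enolate of N,N-dimethylacetamide (not isolated) | [Li+].C=C([O-])N(C)C | intermediate
7 | 3-(2,2-dimethylchroman-6-yl)-N,N-dimethyl-3-oxopropanamide | CN(C)C(=O)CC(=O)c1ccc2OC(C)(C)CCc2c1 | intermediate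
8 | (3S)-3-(2,2-dimethylchroman-6-yl)-3-hydroxy-N,N-dimethylpropanamide | CN(C)C(=O)C[C@H](O)c1ccc2OC(C)(C)CCc2c1 | intermediate
9 | phloroglucinol (benzene-1,3,5-triol) | Oc1cc(O)cc(O)c1 | starting material
10 | 5-(methoxymethoxy)benzene-1,3-diol (not isolated) | COCOc1cc(O)cc(O)c1 | intermediate
11 | 3,5-bis(methoxymethoxy)phenol | COCOc1cc(O)cc(OCOC)c1 | intermediate
12 | tert-butyl (2-methylbut-3-en-2-yl) carbonate | C=CC(C)(C)OC(=O)OC(C)(C)C | starting material
13 | 1,3-bis(methoxymethoxy)-5-[(2-methylbut-3-en-2-yl)oxy]benzene | C=CC(C)(C)Oc1cc(OCOC)cc(OCOC)c1 | intermediate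
14 | 3,5-bis(methoxymethoxy)-6-(3-methylbut-2-en-1-yl)cyclohexa-2,4-dien-1-one (not isolated) | O=C1C=C(OCOC)C=C(OCOC)C1CC=C(C)C | intermediate
15 | 3,5-bis(methoxymethoxy)-2-(3-methylbut-2-en-1-yl)phenol | CC(C)=CCc1c(O)cc(OCOC)cc1OCOC | intermediate
16 | 3,5-bis(methoxymethoxy)-2-(3-methylbut-2-en-1-yl)phenyl isopropylcarbamate | CC(C)=CCc1c(OC(=O)NC(C)C)cc(OCOC)cc1OCOC | intermediate
17 | N-(tert-butyldimethylsilyl) derivative of 16 (not isolated) | CC(C)=CCc1c(OC(=O)N(C(C)C)[Si](C)(C)C(C)(C)C)cc(OCOC)cc1OCOC | intermediate
18 | 6-lithio derivative of 17 (not isolated) | CC(C)=CCc1c(OC(=O)N(C(C)C)[Si](C)(C)C(C)(C)C)c([Li])c(OCOC)cc1OCOC | intermediate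
19 | N-(tert-butyldimethylsilyl)-6-(trimethylsilyl) carbamate (not isolated) | CC(C)=CCc1c(OC(=O)N(C(C)C)[Si](C)(C)C(C)(C)C)c([Si](C)(C)C)c(OCOC)cc1OCOC | intermediate
20 | 3,5-bis(methoxymethoxy)-2-(3-methylbut-2-en-1-yl)-6-(trimethylsilyl)phenyl isopropylcarbamate | CC(C)=CCc1c(OC(=O)NC(C)C)c([Si](C)(C)C)c(OCOC)cc1OCOC | intermediate
21 | 3,5-bis(methoxymethoxy)-2-(3-methylbut-2-en-1-yl)-6-(trimethylsilyl)phenol (not isolated; present as its DBU-H phenoxide) | CC(C)=CCc1c(O)c([Si](C)(C)C)c(OCOC)cc1OCOC | intermediate
22 | 3,5-bis(methoxymethoxy)-2-(3-methylbut-2-en-1-yl)-6-(trimethylsilyl)phenyl trifluoromethanesulfonate | CC(C)=CCc1c(OS(=O)(=O)C(F)(F)F)c([Si](C)(C)C)c(OCOC)cc1OCOC | intermediate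
23 | potassium alkoxide of 8 (not isolated) | [K+].CN(C)C(=O)C[C@H]([O-])c1ccc2OC(C)(C)CCc2c1 | intermediate
24 | 3,5-bis(methoxymethoxy)-6-(3-methylbut-2-en-1-yl)-1,2-didehydrobenzene (aryne, not isolated) | COCOC1=CC(OCOC)=C(CC=C(C)C)C#C1 | intermediate
25 | potassium aryl anion from addition of 23 to 24 (not isolated) | [K+].CN(C)C(=O)C[C@H](Oc1[c-]c(OCOC)cc(OCOC)c1CC=C(C)C)c1ccc2OC(C)(C)CCc2c1 | intermediate
26 | potassium (2S)-4-(dimethylamino)-2-(2,2-dimethylchroman-6-yl)-5,7-bis(methoxymethoxy)-8-(3-methylbut-2-en-1-yl)chroman-4-olate (not isolated; C4 unassigned) | [K+].CC(C)=CCc1c(OCOC)cc(OCOC)c2c1O[C@H](c1ccc3c(c1)CCC(C)(C)O3)CC2([O-])N(C)C | intermediate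
27 | (2S)-2-(2,2-dimethylchroman-6-yl)-5,7-bis(methoxymethoxy)-8-(3-methylbut-2-en-1-yl)chroman-4-one | CC(C)=CCc1c(OCOC)cc(OCOC)c2c1O[C@H](c1ccc3c(c1)CCC(C)(C)O3)CC2=O | intermediate
28 | (2S)-2-(2,2-dimethylchroman-6-yl)-5-hydroxy-7-(methoxymethoxy)-8-(3-methylbut-2-en-1-yl)chroman-4-one (not isolated) | CC(C)=CCc1c(OCOC)cc(O)c2c1O[C@H](c1ccc3c(c1)CCC(C)(C)O3)CC2=O | intermediate
29 | euchrenone a16, (2S)-2-(2,2-dimethylchroman-6-yl)-5,7-dihydroxy-8-(3-methylbut-2-en-1-yl)chroman-4-one | CC(C)=CCc1c(O)cc(O)c2c1O[C@H](c1ccc3c(c1)CCC(C)(C)O3)CC2=O | target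

**Step count and risks**
Total steps: 11. Longest linear sequence: 8 (steps 4 to 11, from phloroglucinol); the ring B/D branch has 3 steps before the union.

Steps most likely to fail:

1. Step 10 (proposed new method). The aryl anion may capture a proton before it reaches the amide carbonyl, or the potassium aldolate may fragment by retro-aldol reaction with erosion of configuration. Fallback by known chemistry, setting out from 8 and 22: the same aryne is generated with KF and 18-crown-6 in THF at −20 °C without KH. Under such conditions a neutral aliphatic alcohol adds across an aryne by O–H insertion, which should give the (S)-aryl ether amide F1 with the stereocentre untouched. Activation of the amide with Tf2O and 2,6-di-tert-butyl-4-methylpyridine in CH2Cl2 (−78 → 0 °C) should give a keteniminium ion that is attacked by C4a (intramolecular Vilsmeier–Haack-type acylation of a phloroglucinol ether, buffered so that neither the MOM ethers nor the benzylic ether meet free acid), giving the cyclic iminium triflate F2. Hydrolysis with aq. NaHCO3 returns to the route at 27.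

2. Step 8. Deprotonation may occur at the benzylic–allylic CH2 of the prenyl group beside the carbamate (with ensuing carbamoyl shift), or between the two MOM ethers, in place of the desired ring position. Fallback, setting out from 11, in which halogen–lithium exchange replaces deprotonation: ortho-bromination with NBS and catalytic i-Pr2NH in CH2Cl2 (hydrogen-bond-directed delivery next to the free hydroxyl) should give 2-bromo-3,5-bis(methoxymethoxy)phenol F3. O-Allylation with 12 and Pd(PPh3)4 as in step 5 (zerovalent palladium inserts only slowly into the electron-rich aryl bromide at 0 °C) should give the bromo aryl tertiary ether F4. Its Claisen rearrangement can reach only the one free ortho carbon and should give the bromo prenyl phenol F5. Silylation of the hydroxyl with (Me3Si)2NH gives the trimethylsilyl ether F6. Bromine–lithium exchange with n-BuLi at −78 °C then triggers the retro-Brook shift of silicon from oxygen to carbon, giving the lithium salt of 21, which is triflated with Tf2O to rejoin the route at 22.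

3. Step 5. The π-allyl cation may alkylate a carbon of the very electron-rich ring, or the linear prenyl ether may form. Fallback, setting out from 11: copper-catalysed propargylic etherification with 3-chloro-3-methylbut-1-yne, CuCl2 (catalytic) and DBU in MeCN at 0 °C should give the aryl 1,1-dimethylpropargyl ether F7. Semi-hydrogenation (H2, Pd/CaCO3 poisoned with Pb(OAc)2, quinoline, EtOAc) returns to the route at 13.

**Further compounds**
F1 | step 10 | (3S)-3-[3,5-bis(methoxymethoxy)-2-(3-methylbut-2-en-1-yl)phenoxy]-3-(2,2-dimethylchroman-6-yl)-N,N-dimethylpropanamide | CN(C)C(=O)C[C@H](Oc1cc(OCOC)cc(OCOC)c1CC=C(C)C)c1ccc2OC(C)(C)CCc2c1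
F2 | step 10 | (2S)-N-[2-(2,2-dimethylchroman-6-yl)-5,7-bis(methoxymethoxy)-8-(3-methylbut-2-en-1-yl)chroman-4-ylidene]-N-methylmethanaminium trifluoromethanesulfonate | CC(C)=CCc1c(OCOC)cc(OCOC)c2c1O[C@H](c1ccc3c(c1)CCC(C)(C)O3)CC2=[N+](C)C.[O-]S(=O)(=O)C(F)(F)F
F3 | step 8 | 2-bromo-3,5-bis(methoxymethoxy)phenol | Oc1cc(OCOC)cc(OCOC)c1Br
F4 | step 8 | 2-bromo-1,5-bis(methoxymethoxy)-3-[(2-methylbut-3-en-2-yl)oxy]benzene | C=CC(C)(C)Oc1cc(OCOC)cc(OCOC)c1Br
F5 | step 8 | 2-bromo-3,5-bis(methoxymethoxy)-6-(3-methylbut-2-en-1-yl)phenol | CC(C)=CCc1c(O)c(Br)c(OCOC)cc1OCOC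
F6 | step 8 | [2-bromo-3,5-bis(methoxymethoxy)-6-(3-methylbut-2-en-1-yl)phenoxy]trimethylsilane | CC(C)=CCc1c(O[Si](C)(C)C)c(Br)c(OCOC)cc1OCOC
F7 | step 5 | 1,3-bis(methoxymethoxy)-5-[(2-methylbut-3-yn-2-yl)oxy]benzene | C#CC(C)(C)Oc1cc(OCOC)cc(OCOC)c1
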